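**Plan**

- Retrosynthesis: ring C is cut at three bonds, C4a–C4, C4–C3 and O1–C2, into an iodophloroglucinol (carried as its triacetate), carbon monoxide and the ring B arylacetylene. In the alkyne, the dihydrofuran O–C2 bond goes back to an epoxide opening by the phenol, the epoxide to an allylic alcohol, and the carbinol C–C bond to an aldehyde plus an alkenyl Grignard reagent.
- Enabling feature: C4 is a lone carbonyl carbon between C4a of ring A and C3, and C4a lies between two equivalent oxygen-bearing carbons (C5 and C8a) of the symmetric phloroglucinol ring, so CO and one alkyne complete ring C whichever oxygen closes.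
- Forward order: 4-bromophenol is prenylated, formylated and alkynylated (ring B); alkenyl addition, resolution, directed epoxidation and 5-exo epoxide opening build the dihydrofuran ring; phloroglucinol is iodinated and acetylated (ring A); ring C is closed last.
- Stereochemistry: the carbinol centre (C3 of the dihydrobenzofuran) comes from a Sharpless kinetic resolution. C2 comes from a hydroxyl-directed threo epoxidation followed by invertive epoxide opening, which gives the trans (2R,3R) pair. The key step creates no stereocentre.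

Key step: step 11

Assumption: in step 11 the excess diethylamine is taken to cleave all three aryl acetates in the flask, so that the annulation delivers the free 5,7-diol.

Abbreviations: prenyl = 3-methylbut-2-en-1-yl; TBS = tert-butyldimethylsilyl; TMS = trimethylsilyl.

**Route**

Step 1
Reactants: 1 4-bromophenol; 2 1-bromo-3-methylbut-2-ene (prenyl bromide)
Product: 3 4-bromo-2-(3-methylbut-2-en-1-yl)phenol
Conditions: NaH, toluene, 0 °C to rt
Reagents that add atoms: none
Why: Ortho C-alkylation of a phenoxide: the sodium phenoxide, held as a tight ion pair in a non-polar solvent, should be prenylated at the carbon next to oxygen in preference to oxygen, and the bromine blocks the para position.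

Step 2
Reactants: 3 4-bromo-2-(3-methylbut-2-en-1-yl)phenol
Product: 4 5-bromo-2-hydroxy-3-(3-methylbut-2-en-1-yl)benzaldehyde
Conditions: MgCl2, Et3N, (CH2O)n, MeCN, reflux; then cold dilute HCl
Reagents that add atoms: paraformaldehyde (formaldehyde), C=O
Why: Magnesium-mediated ortho-formylation (Casnati–Skattebøl reaction): the magnesium phenoxide delivers formaldehyde to the only free ortho position and a second formaldehyde oxidises the benzylic alkoxide to the aldehyde, under basic conditions that spare the prenyl group and the aryl bromide.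

Step 3
Reactants: 4 5-bromo-2-hydroxy-3-(3-methylbut-2-en-1-yl)benzaldehyde; 5 trimethylsilylacetylene
Product: 6 2-hydroxy-3-(3-methylbut-2-en-1-yl)-5-[(trimethylsilyl)ethynyl]benzaldehyde
Conditions: PdCl2(PPh3)2 (cat.), CuI (cat.), Et3N, THF, 65 °C
Reagents that add atoms: none
Why: Sonogashira coupling of the aryl bromide with the terminal alkyne, a reaction that tolerates the free hydroxy aldehyde of 5-bromosalicylaldehydes, while the trisubstituted prenyl alkene is too hindered to compete as a Heck acceptor.

Step 4
Reactants: 6 2-hydroxy-3-(3-methylbut-2-en-1-yl)-5-[(trimethylsilyl)ethynyl]benzaldehyde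
Product: 7 2-[(tert-butyldimethylsilyl)oxy]-3-(3-methylbut-2-en-1-yl)-5-[(trimethylsilyl)ethynyl]benzaldehyde
Conditions: TBSCl, imidazole, DMF, rt
Reagents that add atoms: tert-butyldimethylsilyl chloride, CC(C)(C)[Si](C)(C)Cl
Why: Silylation of the phenol removes the acidic proton before the Grignard and epoxidation steps and gives an aryl silyl ether that fluoride can later cleave without acid.

Step 5
Reactants: 7 2-[(tert-butyldimethylsilyl)oxy]-3-(3-methylbut-2-en-1-yl)-5-[(trimethylsilyl)ethynyl]benzaldehyde; 8 2-methylprop-1-en-1-ylmagnesium bromide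
Product: 9 rac-1-{2-[(tert-butyldimethylsilyl)oxy]-3-(3-methylbut-2-en-1-yl)-5-[(trimethylsilyl)ethynyl]phenyl}-3-methylbut-2-en-1-ol
Conditions: THF, −78 to 0 °C; then aq NH4Cl
Reagents that add atoms: none
Why: 1,2-Addition of an alkenyl Grignard reagent to the aldehyde gives the racemic secondary allylic alcohol, and the low temperature and the magnesium counter-ion should hold back silyl migration from the phenol oxygen to the new alkoxide.

Step 6
Reactants: 9 rac-1-{2-[(tert-butyldimethylsilyl)oxy]-3-(3-methylbut-2-en-1-yl)-5-[(trimethylsilyl)ethynyl]phenyl}-3-methylbut-2-en-1-ol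
Product: 10 (1S)-1-{2-[(tert-butyldimethylsilyl)oxy]-3-(3-methylbut-2-en-1-yl)-5-[(trimethylsilyl)ethynyl]phenyl}-3-methylbut-2-en-1-ol (recovered enantiomer)
Conditions: Ti(OiPr)4, diisopropyl L-(+)-tartrate, t-BuOOH (0.6 equiv), 4 Å MS, CH2Cl2, −20 °C
Reagents that add atoms: none
Why: Sharpless kinetic resolution: the Ti(OiPr)4/L-(+)-tartrate complex epoxidises only the titanium-bound allylic alkoxide (the prenyl alkene is inert) and should consume the (R)-enantiomer much faster, giving a separable erythro epoxy alcohol, so that the slow-reacting (S)-alcohol (S because the aryl group outranks the alkenyl group) is recovered in high enantiomeric purity once conversion passes one half.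

Step 7
Reactants: 10 (1S)-1-{2-[(tert-butyldimethylsilyl)oxy]-3-(3-methylbut-2-en-1-yl)-5-[(trimethylsilyl)ethynyl]phenyl}-3-methylbut-2-en-1-ol
Product: 11 (R)-{2-[(tert-butyldimethylsilyl)oxy]-3-(3-methylbut-2-en-1-yl)-5-[(trimethylsilyl)ethynyl]phenyl}[(2S)-3,3-dimethyloxiran-2-yl]methanol (threo)
Conditions: VO(acac)2 (cat.), t-BuOOH, CH2Cl2, 0 °C
Reagents that add atoms: tert-butyl hydroperoxide, CC(C)(C)OO
Why: Hydroxyl-directed vanadium-catalysed epoxidation: only the alkene next to the carbinol is epoxidised, and because the cis-methyl group forces the carbinol hydrogen into the alkene plane (1,3-allylic strain), oxygen should be delivered syn to the hydroxyl on the face that gives the threo (1R,2S) epoxy alcohol, which sets the epoxide carbon that becomes C2 of the dihydrobenzofuran.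

Step 8
Reactants: 11 (R)-{2-[(tert-butyldimethylsilyl)oxy]-3-(3-methylbut-2-en-1-yl)-5-[(trimethylsilyl)ethynyl]phenyl}[(2S)-3,3-dimethyloxiran-2-yl]methanol
Product: 13 2-[(2R,3R)-5-ethynyl-3-hydroxy-7-(3-methylbut-2-en-1-yl)-2,3-dihydro-1-benzofuran-2-yl]propan-2-ol, via epoxy phenol 12 (not isolated)
Conditions: TBAF (3 equiv), THF, 0 °C to rt
Reagents that add atoms: none
Why: Fluoride removes the aryl silyl ether and the alkynyl silane, and the phenoxide should open the epoxide at its less substituted carbon in a 5-exo-tet cyclisation with inversion, so that the threo epoxy alcohol becomes the trans (2R,3R) dihydrobenzofuranol while the carbinol centre is untouched.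

Step 9
Reactants: 14 phloroglucinol (benzene-1,3,5-triol)
Product: 15 2-iodobenzene-1,3,5-triol
Conditions: I2 (1 equiv), NaHCO3, THF/H2O, 0 °C; used at once
Reagents that add atoms: iodine, II
Why: Electrophilic aromatic iodination of the highly activated ring, whose three free positions are equivalent, so that one equivalent of iodine under bicarbonate buffering should give the mono-iodide.

Step 10
Reactants: 15 2-iodobenzene-1,3,5-triol
Product: 16 2-iodobenzene-1,3,5-triyl triacetate
Conditions: Ac2O, pyridine, DMAP (cat.), CH2Cl2, 0 °C to rt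
Reagents that add atoms: acetic anhydride, CC(=O)OC(C)=O
Why: Acetylation of the three phenols under basic conditions gives a storable, less electron-rich aryl iodide whose ortho oxygens stay masked until the amine of the next step frees them.

Step 11
Reactants: 16 2-iodobenzene-1,3,5-triyl triacetate; 17 carbon monoxide; 13 2-[(2R,3R)-5-ethynyl-3-hydroxy-7-(3-methylbut-2-en-1-yl)-2,3-dihydro-1-benzofuran-2-yl]propan-2-ol
Product: 20 CNP0172554.2 (5,7-dihydroxy-2-[(2R,3R)-3-hydroxy-2-(2-hydroxypropan-2-yl)-7-(3-methylbut-2-en-1-yl)-2,3-dihydro-1-benzofuran-5-yl]-4H-chromen-4-one), via triacetoxyphenyl ynone 18 (not isolated), via trihydroxyphenyl enaminone 19 (not isolated)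
Conditions: PdCl2(PPh3)2 (cat.), dppp, thiourea, Et2NH (excess), DBU, DMF, CO (1 atm), 40 °C
Reagents that add atoms: none
Why: The divalent palladium precatalyst is reduced to zerovalent palladium, which inserts into the C–I bond of 16; CO insertion gives the aroylpalladium species, and coupling with the terminal alkyne of 13 forms C4a–C4 and C4–C3 in ynone 18. Diethylamine then adds to the ynone and cleaves the aryl acetates, and a freed ortho hydroxyl of enaminone 19 attacks C2 and expels the amine, which forms O1–C2. The closest known reaction type is the palladium-catalysed carbonylative annulation of 2-iodophenol acetates with terminal arylacetylenes to flavones. Ring C closes in a 6-endo mode (6-endo-trig addition–elimination on the enaminone, 6-endo-dig overall with respect to the ynone), and no stereocentre is formed or touched. The step needs CO uptake to outrun direct alkyne coupling and 6-endo closure to outrun 5-exo closure to the aurone; the acetates keep the ortho oxygens masked until the ynone exists, and the secondary amine channels the closure through the enaminone. Because C4a lies between two equivalent acetoxy-bearing carbons, either oxygen gives the same ring C and no regiochemical choice arises.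

**Compound list**

1 | 4-bromophenol | Oc1ccc(Br)cc1 | starting material
2 | 1-bromo-3-methylbut-2-ene | CC(C)=CCBr | starting material
3 | 4-bromo-2-(3-methylbut-2-en-1-yl)phenol | CC(C)=CCc1cc(Br)ccc1O | intermediate
4 | 5-bromo-2-hydroxy-3-(3-methylbut-2-en-1-yl)benzaldehyde | CC(C)=CCc1cc(Br)cc(C=O)c1O | intermediate
5 | trimethylsilylacetylene | C#C[Si](C)(C)C | starting material
6 | 2-hydroxy-3-(3-methylbut-2-en-1-yl)-5-[(trimethylsilyl)ethynyl]benzaldehyde | CC(C)=CCc1cc(C#C[Si](C)(C)C)cc(C=O)c1O | intermediate
7 | 2-[(tert-butyldimethylsilyl)oxy]-3-(3-methylbut-2-en-1-yl)-5-[(trimethylsilyl)ethynyl]benzaldehyde | CC(C)=CCc1cc(C#C[Si](C)(C)C)cc(C=O)c1O[Si](C)(C)C(C)(C)C | intermediate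
8 | 2-methylprop-1-en-1-ylmagnesium bromide | CC(C)=C[Mg]Br | starting material
9 | rac-1-{2-[(tert-butyldimethylsilyl)oxy]-3-(3-methylbut-2-en-1-yl)-5-[(trimethylsilyl)ethynyl]phenyl}-3-methylbut-2-en-1-ol | CC(C)=CCc1cc(C#C[Si](C)(C)C)cc(C(O)C=C(C)C)c1O[Si](C)(C)C(C)(C)C | intermediate
10 | (1S)-1-{2-[(tert-butyldimethylsilyl)oxy]-3-(3-methylbut-2-en-1-yl)-5-[(trimethylsilyl)ethynyl]phenyl}-3-methylbut-2-en-1-ol | CC(C)=C[C@H](O)c1cc(C#C[Si](C)(C)C)cc(CC=C(C)C)c1O[Si](C)(C)C(C)(C)C | intermediate
11 | (R)-{2-[(tert-butyldimethylsilyl)oxy]-3-(3-methylbut-2-en-1-yl)-5-[(trimethylsilyl)ethynyl]phenyl}[(2S)-3,3-dimethyloxiran-2-yl]methanol | CC1(C)O[C@H]1[C@H](O)c2cc(C#C[Si](C)(C)C)cc(CC=C(C)C)c2O[Si](C)(C)C(C)(C)C | intermediate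
12 | (R)-[(2S)-3,3-dimethyloxiran-2-yl][5-ethynyl-2-hydroxy-3-(3-methylbut-2-en-1-yl)phenyl]methanol (present as its phenoxide) | CC1(C)O[C@H]1[C@H](O)c2cc(C#C)cc(CC=C(C)C)c2O | intermediate (not isolated)
13 | 2-[(2R,3R)-5-ethynyl-3-hydroxy-7-(3-methylbut-2-en-1-yl)-2,3-dihydro-1-benzofuran-2-yl]propan-2-ol | CC(C)=CCc1cc(C#C)cc2c1O[C@@H](C(C)(C)O)[C@@H]2O | intermediate
14 | phloroglucinol (benzene-1,3,5-triol) | Oc1cc(O)cc(O)c1 | starting material
15 | 2-iodobenzene-1,3,5-triol | Oc1cc(O)c(I)c(O)c1 | intermediate
16 | 2-iodobenzene-1,3,5-triyl triacetate | CC(=O)Oc1cc(OC(C)=O)c(I)c(OC(C)=O)c1 | intermediate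
17 | carbon monoxide | [C-]#[O+] | starting material
18 | 2-{3-[(2R,3R)-3-hydroxy-2-(2-hydroxypropan-2-yl)-7-(3-methylbut-2-en-1-yl)-2,3-dihydro-1-benzofuran-5-yl]prop-2-ynoyl}benzene-1,3,5-triyl triacetate | CC(C)=CCc1cc(C#CC(=O)c2c(OC(C)=O)cc(OC(C)=O)cc2OC(C)=O)cc2c1O[C@@H](C(C)(C)O)[C@@H]2O | intermediate (not isolated)
19 | 3-(diethylamino)-3-[(2R,3R)-3-hydroxy-2-(2-hydroxypropan-2-yl)-7-(3-methylbut-2-en-1-yl)-2,3-dihydro-1-benzofuran-5-yl]-1-(2,4,6-trihydroxyphenyl)prop-2-en-1-one | CC(C)=CCc1cc(C(=CC(=O)c2c(O)cc(O)cc2O)N(CC)CC)cc2c1O[C@@H](C(C)(C)O)[C@@H]2O | intermediate (not isolated)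
20 | CNP0172554.2, 5,7-dihydroxy-2-[(2R,3R)-3-hydroxy-2-(2-hydroxypropan-2-yl)-7-(3-methylbut-2-en-1-yl)-2,3-dihydro-1-benzofuran-5-yl]-4H-chromen-4-one | CC(C)=CCc1cc(-c2cc(=O)c3c(O)cc(O)cc3o2)cc2c1O[C@@H](C(C)(C)O)[C@@H]2O | target

**Step count**

Total: 11 steps. Longest linear sequence: 9 steps (steps 1 to 8, then step 11); the ring A piece takes 2 steps (9 and 10).

**Steps most likely to fail**

1. Step 11. The acetates may be aminolysed before oxidative addition, after which the electron-rich ring can lose iodine; oxidative addition at the doubly ortho-substituted C–I bond may be slow; or the alkyne may couple without CO uptake. Fallback, setting out from 13 and returning at 18: the carbonyl carbon is brought in as an acid chloride, so no CO is needed. 2,4,6-Trihydroxybenzoic acid F1 is peracetylated (Ac2O, pyridine) to 2,4,6-triacetoxybenzoic acid F2, which oxalyl chloride and catalytic DMF convert into 2,4,6-triacetoxybenzoyl chloride F3. A copper-cocatalysed acyl Sonogashira coupling of F3 with 13 (PdCl2(PPh3)2, CuI, Et3N, THF, rt) should give ynone 18, which is then treated with Et2NH and DBU in DMF to close ring C and give 20.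

2. Step 6. The rate difference between the two enantiomers may be too small, because the alkene carries a cis-methyl group and the carbinol a bulky ortho-silyloxyaryl group, so the recovered alcohol may be of low enantiomeric purity; at best half of the material is kept. Fallback, setting out from 7 and returning at 10: the carbinol centre is made by catalytic asymmetric alkenylation and not by resolution. Grignard reagent 8 is transmetalated with ZnCl2 to bis(2-methylprop-1-en-1-yl)zinc F4, the magnesium halide is removed or sequestered with a diamine, and F4 is added to aldehyde 7 in the presence of catalytic (−)-3-exo-morpholinoisoborneol, the ligand enantiomer being the one that gives the S carbinol; this should deliver 10 directly.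

3. Step 7. Threo selectivity may be insufficient, or the doubly activated carbinol may be oxidised to the enone. Fallback, setting out from 9 and returning at 13: the configuration is corrected by inversion at the carbinol and not by substrate-directed epoxidation. Sharpless epoxidation of 9 with Ti(OiPr)4, diisopropyl L-(+)-tartrate and t-BuOOH, taken to about half conversion, should give the erythro epoxy alcohol (S)-{2-[(tert-butyldimethylsilyl)oxy]-3-(3-methylbut-2-en-1-yl)-5-[(trimethylsilyl)ethynyl]phenyl}[(2S)-3,3-dimethyloxiran-2-yl]methanol F5, in which the epoxide carbon already has the needed configuration. Mitsunobu inversion with 4-nitrobenzoic acid, PPh3 and DIAD gives (R)-{2-[(tert-butyldimethylsilyl)oxy]-3-(3-methylbut-2-en-1-yl)-5-[(trimethylsilyl)ethynyl]phenyl}[(2S)-3,3-dimethyloxiran-2-yl]methyl 4-nitrobenzoate F6. K2CO3 in MeOH then cleaves the ester, the alkynyl silane and the aryl silyl ether, and the phenoxide closes through 12 to 13.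

**Further compounds**

F1 | step 11 | 2,4,6-trihydroxybenzoic acid | OC(=O)c1c(O)cc(O)cc1O
F2 | step 11 | 2,4,6-triacetoxybenzoic acid | CC(=O)Oc1cc(OC(C)=O)c(C(O)=O)c(OC(C)=O)c1
F3 | step 11 | 2,4,6-triacetoxybenzoyl chloride | CC(=O)Oc1cc(OC(C)=O)c(C(Cl)=O)c(OC(C)=O)c1
F4 | step 6 | bis(2-methylprop-1-en-1-yl)zinc | CC(C)=C[Zn]C=C(C)C
F5 | step 7 | (S)-{2-[(tert-butyldimethylsilyl)oxy]-3-(3-methylbut-2-en-1-yl)-5-[(trimethylsilyl)ethynyl]phenyl}[(2S)-3,3-dimethyloxiran-2-yl]methanol | CC1(C)O[C@H]1[C@@H](O)c2cc(C#C[Si](C)(C)C)cc(CC=C(C)C)c2O[Si](C)(C)C(C)(C)C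
F6 | step 7 | (R)-{2-[(tert-butyldimethylsilyl)oxy]-3-(3-methylbut-2-en-1-yl)-5-[(trimethylsilyl)ethynyl]phenyl}[(2S)-3,3-dimethyloxiran-2-yl]methyl 4-nitrobenzoate | CC1(C)O[C@H]1[C@H](OC(=O)c3ccc(cc3)[N+](=O)[O-])c2cc(C#C[Si](C)(C)C)cc(CC=C(C)C)c2O[Si](C)(C)C(C)(C)C
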